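## Retrosynthetic overview

1. The target is traced back, by desilylation and SeO2 allylic hydroxylation at C7, to 19-acetoxy-15-silyloxy-labda-8(17),13Z-dien-2-one, and this to a 3β,19-diacetoxy-2-ketone from which SmI2 excises the C3 oxygen.
2. Key disconnection: C4–C5 together with C9–C10. An acyclic trienyl α,β-epoxy ketone carrying an allylsilane is folded by MeAlCl2; ring A closes first (C4–C5), ring B second (C9–C10), in one operation.
3. Enabling feature: in ring A the quaternary C4 is flanked by the C3 methylene that is α to the C2 ketone, so C3 can carry the oxirane oxygen that triggers closure at C4 and then lose it again. In ring B the exocyclic C8=C17 methylene is the footprint of an allylsilane. C4, C5=C10 and C9=C8 stand in the head-to-tail 1,5-diene relationship.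
4. The epoxy ketone comes from a Z-enone (CBS reduction, hydroxyl-directed epoxidation, oxidation: the C2 carbinol relays chirality to C3/C4 and is then erased), itself made by Nozaki–Hiyama–Kishi union of a polyene aldehyde with a Z-iodoalkene.
5. The polyene aldehyde comes from a B-alkyl Suzuki coupling (Z side-chain olefin), acetoacetate dianion alkylation / enol triflate / Kumada coupling (allylsilane) and zirconium-catalysed carboalumination (E olefin).

Key step: step 21

Remark: names use labdane numbering (ring A = C1–C5, C10; ring B = C5–C10; side chain C11–C16; C17 exocyclic methylene; C18 methyl and C19 oxygenated carbon on C4; C20 methyl on C10). The target is read as (4S,5R,7R,9R,10S)-19-acetoxy-7α,15-dihydroxylabda-8(17),13Z-dien-2-one, with α/β referring to the usual drawing with the C10 methyl β. Compounds 1, 5, 9 and 14 are taken as commercial.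

## Route

Step 1
Reactants: 1 prop-2-yn-1-ol
Product: 3 (Z)-3-iodo-2-methylprop-2-en-1-ol, via cyclic alkenylmagnesium alkoxide 2 (not isolated)
Conditions: MeMgBr (3 equiv), CuI (10 mol %), THF, −10 °C to rt; then I2, −10 °C
Reagents that add atoms: methylmagnesium bromide, C[Mg]Br; iodine, [I][I]
Why: Copper-catalysed anti-carbomagnesiation of the propargylic alkoxide delivers methyl to the internal carbon and magnesium to the terminal carbon within a five-membered chelate, and iodinolysis with retention should give the Z iodoalkene (iodine cis to CH2OH).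

Step 2
Reactants: 3 (Z)-3-iodo-2-methylprop-2-en-1-ol
Product: 4 tert-butyl{[(Z)-3-iodo-2-methylprop-2-en-1-yl]oxy}dimethylsilane
Conditions: TBSCl, imidazole, DMF, 0 °C to rt
Reagents that add atoms: tert-butyldimethylsilyl chloride, CC(C)(C)[Si](C)(C)Cl
Why: Routine silylation of a primary alcohol, which leaves the vinyl iodide and its geometry untouched.

Step 3
Reactants: 5 but-2-yn-1-ol
Product: 7 (Z)-3-iodobut-2-en-1-ol, via sodium cyclic alkenylaluminate 6 (not isolated)
Conditions: NaAlH2(OCH2CH2OCH3)2, THF, 0 °C to rt; then I2, −78 °C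
Reagents that add atoms: iodine, [I][I]
Why: Hydroxyl-directed trans-hydroalumination of the propargylic alcohol places aluminium on the methyl-bearing carbon cis to CH2O, and iodinolysis with retention should give the Z iodide.

Step 4
Reactants: 7 (Z)-3-iodobut-2-en-1-ol
Product: 8 tert-butyl{[(Z)-3-iodobut-2-en-1-yl]oxy}diphenylsilane
Conditions: TBDPSCl, imidazole, DMF, rt
Reagents that add atoms: tert-butyldiphenylsilyl chloride, CC(C)(C)[Si](Cl)(c1ccccc1)c1ccccc1
Why: Routine silylation, with the TBDPS group chosen to outlast the later TBS cleavages.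

Step 5
Reactants: 9 (but-3-yn-1-yloxy)(tert-butyl)dimethylsilane
Product: 12 (E)-5-[(tert-butyldimethylsilyl)oxy]-3-methylpent-2-en-1-ol, via alkenyldimethylalane 10 (not isolated), via lithium alkenylalanate 11 (not isolated)
Conditions: Me3Al, Cp2ZrCl2 (20 mol %), CH2Cl2, 0 °C to rt; then n-BuLi, THF, −78 °C; (CH2O)n, to rt
Reagents that add atoms: trimethylaluminium, C[Al](C)C; paraformaldehyde (as formaldehyde), C=O
Why: Zirconium-catalysed syn-methylalumination (Negishi carboalumination) of the terminal alkyne fixes the E trisubstituted olefin, and the alanate is hydroxymethylated by formaldehyde with retention.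

Step 6
Reactants: 12 (E)-5-[(tert-butyldimethylsilyl)oxy]-3-methylpent-2-en-1-ol
Product: 13 {[(E)-5-bromo-3-methylpent-3-en-1-yl]oxy}(tert-butyl)dimethylsilane
Conditions: CBr4, PPh3, CH2Cl2, 0 °C
Reagents that add atoms: carbon tetrabromide, BrC(Br)(Br)Br
Why: Appel bromination of the primary allylic alcohol proceeds by SN2 displacement without allylic transposition or loss of the TBS ether.

Step 7
Reactants: 14 ethyl 3-oxobutanoate; 13 {[(E)-5-bromo-3-methylpent-3-en-1-yl]oxy}(tert-butyl)dimethylsilane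
Product: 16 ethyl (E)-9-[(tert-butyldimethylsilyl)oxy]-7-methyl-3-oxonon-6-enoate, via acetoacetate dianion 15 (not isolated)
Conditions: NaH, then n-BuLi, THF, 0 °C; then 13, 0 °C
Reagents that add atoms: none
Why: The acetoacetate dianion alkylates at its more nucleophilic terminal (γ) carbon with the allylic bromide, a classical dianion alkylation.

Step 8
Reactants: 16 ethyl (E)-9-[(tert-butyldimethylsilyl)oxy]-7-methyl-3-oxonon-6-enoate
Product: 18 ethyl (2Z,6E)-9-[(tert-butyldimethylsilyl)oxy]-7-methyl-3-{[(trifluoromethyl)sulfonyl]oxy}nona-2,6-dienoate, via sodium Z-enolate 17 (not isolated)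
Conditions: NaH, THF, 0 °C; then PhNTf2, 0 °C to rt
Reagents that add atoms: N-phenylbis(trifluoromethanesulfonimide), O=S(=O)(N(c1ccccc1)S(=O)(=O)C(F)(F)F)C(F)(F)F
Why: The chelated sodium enolate of the β-keto ester is Z, and O-sulfonylation should trap it as the Z enol triflate (triflate cis to the ester).

Step 9
Reactants: 18 ethyl (2Z,6E)-9-[(tert-butyldimethylsilyl)oxy]-7-methyl-3-{[(trifluoromethyl)sulfonyl]oxy}nona-2,6-dienoate
Product: 19 ethyl (2Z,6E)-9-[(tert-butyldimethylsilyl)oxy]-7-methyl-3-[(trimethylsilyl)methyl]nona-2,6-dienoate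
Conditions: Me3SiCH2MgCl, Pd(PPh3)4 (5 mol %), THF, 0 °C to rt
Reagents that add atoms: (trimethylsilyl)methylmagnesium chloride, C[Si](C)(C)C[Mg]Cl
Why: Kumada coupling of the enol triflate with the silylmethyl Grignard reagent proceeds with retention and faster than addition to the ester, giving the allylsilane with CH2SiMe3 cis to the ester.

Step 10
Reactants: 19 ethyl (2Z,6E)-9-[(tert-butyldimethylsilyl)oxy]-7-methyl-3-[(trimethylsilyl)methyl]nona-2,6-dienoate
Product: 20 (2Z,6E)-9-[(tert-butyldimethylsilyl)oxy]-7-methyl-3-[(trimethylsilyl)methyl]nona-2,6-dien-1-ol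
Conditions: i-Bu2AlH (2.2 equiv), CH2Cl2, −78 °C
Reagents that add atoms: none
Why: i-Bu2AlH reduces the enoate 1,2 to the allylic alcohol without touching the silyl ether, the allylsilane or the olefin geometry.

Step 11
Reactants: 20 (2Z,6E)-9-[(tert-butyldimethylsilyl)oxy]-7-methyl-3-[(trimethylsilyl)methyl]nona-2,6-dien-1-ol
Product: 21 (2Z,6E)-9-[(tert-butyldimethylsilyl)oxy]-7-methyl-3-[(trimethylsilyl)methyl]nona-2,6-dienal
Conditions: MnO2, CH2Cl2, rt
Reagents that add atoms: none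
Why: MnO2 oxidises only the allylic alcohol under neutral conditions that spare the acid-sensitive allylsilane.

Step 12
Reactants: 21 (2Z,6E)-9-[(tert-butyldimethylsilyl)oxy]-7-methyl-3-[(trimethylsilyl)methyl]nona-2,6-dienal
Product: 22 tert-butyldimethyl{[(3E,7Z)-3-methyl-7-[(trimethylsilyl)methyl]deca-3,7,9-trien-1-yl]oxy}silane
Conditions: Ph3PCH3Br, KOtBu, THF, 0 °C
Reagents that add atoms: methyltriphenylphosphonium bromide, C[P+](c1ccccc1)(c1ccccc1)c1ccccc1.[Br-]
Why: Wittig methylenation of the enal gives the terminal 1,3-diene needed for selective hydroboration.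

Step 13
Reactants: 22 tert-butyldimethyl{[(3E,7Z)-3-methyl-7-[(trimethylsilyl)methyl]deca-3,7,9-trien-1-yl]oxy}silane; 8 tert-butyl{[(Z)-3-iodobut-2-en-1-yl]oxy}diphenylsilane
Product: 24 (2Z,6Z,10E)-13-[(tert-butyldimethylsilyl)oxy]-1-[(tert-butyldiphenylsilyl)oxy]-3,11-dimethyl-7-[(trimethylsilyl)methyl]trideca-2,6,10-triene, via B-alkyl-9-borabicyclononane 23 (not isolated)
Conditions: 9-BBN, THF, 0 °C to rt; then 8, PdCl2(dppf) (5 mol %), AsPh3, Cs2CO3, DMF/H2O, rt
Reagents that add atoms: none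
Why: 9-BBN hydroborates only the monosubstituted terminal olefin at its terminal carbon, and the B-alkyl Suzuki–Miyaura coupling with the Z iodoalkene proceeds with retention to set the Z trisubstituted side-chain olefin.

Step 14
Reactants: 24 (2Z,6Z,10E)-13-[(tert-butyldimethylsilyl)oxy]-1-[(tert-butyldiphenylsilyl)oxy]-3,11-dimethyl-7-[(trimethylsilyl)methyl]trideca-2,6,10-triene
Product: 25 (3E,7Z,11Z)-13-[(tert-butyldiphenylsilyl)oxy]-3,11-dimethyl-7-[(trimethylsilyl)methyl]trideca-3,7,11-trien-1-ol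
Conditions: pyridinium p-toluenesulfonate (0.2 equiv), MeOH, rt
Reagents that add atoms: none
Why: Mild acid methanolysis removes the primary alkyl TBS ether selectively in the presence of the more robust TBDPS ether and the allylsilane.

Step 15
Reactants: 25 (3E,7Z,11Z)-13-[(tert-butyldiphenylsilyl)oxy]-3,11-dimethyl-7-[(trimethylsilyl)methyl]trideca-3,7,11-trien-1-ol
Product: 26 (3E,7Z,11Z)-13-[(tert-butyldiphenylsilyl)oxy]-3,11-dimethyl-7-[(trimethylsilyl)methyl]trideca-3,7,11-trienal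
Conditions: Dess–Martin periodinane, pyridine, CH2Cl2, 0 °C; used directly
Reagents that add atoms: none
Why: Dess–Martin oxidation under buffered, non-basic conditions gives the β,γ-unsaturated aldehyde without conjugation of the olefin.

Step 16
Reactants: 26 (3E,7Z,11Z)-13-[(tert-butyldiphenylsilyl)oxy]-3,11-dimethyl-7-[(trimethylsilyl)methyl]trideca-3,7,11-trienal; 4 tert-butyl{[(Z)-3-iodo-2-methylprop-2-en-1-yl]oxy}dimethylsilane
Product: 28 rac-(2Z,6E,10Z,14Z)-1-[(tert-butyldimethylsilyl)oxy]-16-[(tert-butyldiphenylsilyl)oxy]-2,6,14-trimethyl-10-[(trimethylsilyl)methyl]hexadeca-2,6,10,14-tetraen-4-ol, via alkenylchromium dichloride 27 (not isolated)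
Conditions: CrCl2 (5 equiv), NiCl2 (2 mol %), DMSO, rt
Reagents that add atoms: none
Why: Nozaki–Hiyama–Kishi coupling generates an alkenylchromium species that adds to the enolisable aldehyde without deprotonating it and with retention of the Z geometry, the racemic carbinol centre being erased in the next step.

Step 17
Reactants: 28 rac-(2Z,6E,10Z,14Z)-1-[(tert-butyldimethylsilyl)oxy]-16-[(tert-butyldiphenylsilyl)oxy]-2,6,14-trimethyl-10-[(trimethylsilyl)methyl]hexadeca-2,6,10,14-tetraen-4-ol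
Product: 29 (2Z,6E,10Z,14Z)-1-[(tert-butyldimethylsilyl)oxy]-16-[(tert-butyldiphenylsilyl)oxy]-2,6,14-trimethyl-10-[(trimethylsilyl)methyl]hexadeca-2,6,10,14-tetraen-4-one
Conditions: Dess–Martin periodinane, pyridine, CH2Cl2, 0 °C
Reagents that add atoms: none
Why: Dess–Martin oxidation of the allylic alcohol gives the Z enone without isomerising the olefin.

Step 18
Reactants: 29 (2Z,6E,10Z,14Z)-1-[(tert-butyldimethylsilyl)oxy]-16-[(tert-butyldiphenylsilyl)oxy]-2,6,14-trimethyl-10-[(trimethylsilyl)methyl]hexadeca-2,6,10,14-tetraen-4-one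
Product: 30 (4R,2Z,6E,10Z,14Z)-1-[(tert-butyldimethylsilyl)oxy]-16-[(tert-butyldiphenylsilyl)oxy]-2,6,14-trimethyl-10-[(trimethylsilyl)methyl]hexadeca-2,6,10,14-tetraen-4-ol
Conditions: (S)-1-methyl-3,3-diphenyltetrahydro-1H,3H-pyrrolo[1,2-c][1,3,2]oxazaborole (20 mol %), catecholborane, toluene, −78 °C
Reagents that add atoms: none
Why: Corey–Bakshi–Shibata reduction with the S oxazaborolidine, the alkenyl group acting as the large substituent, should deliver hydride to give the R allylic alcohol.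

Step 19
Reactants: 30 (4R,2Z,6E,10Z,14Z)-1-[(tert-butyldimethylsilyl)oxy]-16-[(tert-butyldiphenylsilyl)oxy]-2,6,14-trimethyl-10-[(trimethylsilyl)methyl]hexadeca-2,6,10,14-tetraen-4-ol
Product: 31 (2R,3S,4R,6E,10Z,14Z)-2,3-epoxy-1-[(tert-butyldimethylsilyl)oxy]-16-[(tert-butyldiphenylsilyl)oxy]-2,6,14-trimethyl-10-[(trimethylsilyl)methyl]hexadeca-6,10,14-trien-4-ol (threo)
Conditions: VO(acac)2 (5 mol %), t-BuOOH, CH2Cl2, 0 °C
Reagents that add atoms: tert-butyl hydroperoxide, CC(C)(C)OO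
Why: Vanadium-catalysed hydroxyl-directed epoxidation attacks only the allylic olefin, and 1,3-allylic strain between the carbinol substituent and the cis CH2OTBS group should favour the threo epoxy alcohol, from which the minor diastereomer is separated.

Step 20
Reactants: 31 (2R,3S,4R,6E,10Z,14Z)-2,3-epoxy-1-[(tert-butyldimethylsilyl)oxy]-16-[(tert-butyldiphenylsilyl)oxy]-2,6,14-trimethyl-10-[(trimethylsilyl)methyl]hexadeca-6,10,14-trien-4-ol
Product: 32 (2R,3R,6E,10Z,14Z)-2,3-epoxy-1-[(tert-butyldimethylsilyl)oxy]-16-[(tert-butyldiphenylsilyl)oxy]-2,6,14-trimethyl-10-[(trimethylsilyl)methyl]hexadeca-6,10,14-trien-4-one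
Conditions: Dess–Martin periodinane, pyridine, CH2Cl2, 0 °C
Reagents that add atoms: none
Why: Dess–Martin oxidation converts the carbinol, whose stereochemical task is done, into the ketone that later allows reductive removal of the C3 oxygen.

Step 21
Reactants: 32 (2R,3R,6E,10Z,14Z)-2,3-epoxy-1-[(tert-butyldimethylsilyl)oxy]-16-[(tert-butyldiphenylsilyl)oxy]-2,6,14-trimethyl-10-[(trimethylsilyl)methyl]hexadeca-6,10,14-trien-4-one
Product: 33 3β-hydroxy-19-[(tert-butyldimethylsilyl)oxy]-15-[(tert-butyldiphenylsilyl)oxy]labda-8(17),13Z-dien-2-one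
Conditions: MeAlCl2 (2.5 equiv), CH2Cl2, −78 to −40 °C, dilute
Reagents that add atoms: none
Why: Proposed new method: MeAlCl2 bound to the oxirane oxygen (held also by the adjacent C2 carbonyl) should weaken the C4–O bond while the C5=C10 olefin attacks C4 from the back, the developing C10 cation being taken by C9 of the allylsilane and the β-silyl cation losing Me3Si to leave the C8=C17 methylene; the closest known reaction type is the Lewis-acid, epoxide-initiated cation–olefin bicyclisation terminated by an allylsilane, here extended to an α,β-epoxy ketone as initiator. Ring A closes by 6-endo attack of the C5=C10 olefin on C4 (C4–C5 bond, anti opening of the oxirane) and ring B by 6-endo attack of C10 on the allylsilane γ-carbon C9 (C9–C10 bond), both through a chair–chair array. C4 is set by inversion at the stereodefined oxirane carbon, so that the CH2OTBS group cis to C2 on the oxirane becomes axial (C19) and the methyl equatorial; C5 and C10 follow from anti addition across the E olefin (trans fusion, axial C20), C9 from the geometry of the allylsilane (equatorial side chain), and the absolute sense of all four from the oxirane C3, whose oxygen sits equatorial (3β) in the chair. The step needs C4–O rather than C3–O cleavage, secured because C4 is tertiary while C3 is α to the carbonyl, and termination after two rings, secured by fast desilylation of the allylsilane. A competing 1,2-acyl or hydride shift needs a free C4 cation, which the concerted backside participation of the pre-organised olefin should avoid, and MeAlCl2 scavenges protons that would cleave the allylsilane.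

Step 22
Reactants: 33 3β-hydroxy-19-[(tert-butyldimethylsilyl)oxy]-15-[(tert-butyldiphenylsilyl)oxy]labda-8(17),13Z-dien-2-one
Product: 34 3β,19-dihydroxy-15-[(tert-butyldiphenylsilyl)oxy]labda-8(17),13Z-dien-2-one
Conditions: HF·pyridine, pyridine, THF, 0 °C
Reagents that add atoms: none
Why: Buffered HF·pyridine cleaves the primary TBS ether much faster than the TBDPS ether.

Step 23
Reactants: 34 3β,19-dihydroxy-15-[(tert-butyldiphenylsilyl)oxy]labda-8(17),13Z-dien-2-one
Product: 35 3β,19-diacetoxy-15-[(tert-butyldiphenylsilyl)oxy]labda-8(17),13Z-dien-2-one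
Conditions: Ac2O, pyridine, 4-(dimethylamino)pyridine (0.1 equiv), CH2Cl2, 0 °C
Reagents that add atoms: acetic anhydride, CC(=O)OC(C)=O
Why: Acetylation catalysed by 4-(dimethylamino)pyridine esterifies both the hindered C3 hydroxyl and the C19 hydroxyl, installing at once the acetate of the target and the leaving group for the next step.

Step 24
Reactants: 35 3β,19-diacetoxy-15-[(tert-butyldiphenylsilyl)oxy]labda-8(17),13Z-dien-2-one
Product: 36 19-acetoxy-15-[(tert-butyldiphenylsilyl)oxy]labda-8(17),13Z-dien-2-one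
Conditions: SmI2 (2.2 equiv), THF/MeOH, −78 °C
Reagents that add atoms: none
Why: SmI2 reduces α-acyloxy ketones by electron transfer to the carbonyl, loss of the α-acetate and protonation of the samarium enolate, so only the C3 acetate is excised and the C3 stereocentre disappears.

Step 25
Reactants: 36 19-acetoxy-15-[(tert-butyldiphenylsilyl)oxy]labda-8(17),13Z-dien-2-one
Product: 37 19-acetoxy-7α-hydroxy-15-[(tert-butyldiphenylsilyl)oxy]labda-8(17),13Z-dien-2-one
Conditions: SeO2 (0.5 equiv), t-BuOOH, CH2Cl2, rt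
Reagents that add atoms: tert-butyl hydroperoxide, CC(C)(C)OO; selenium dioxide (oxygen carrier), O=[Se]=O
Why: Selenium dioxide allylic oxidation (ene reaction, then 2,3-sigmatropic shift) of the exocyclic methylene should hydroxylate C7 from the axial α face, while the side-chain olefin is deactivated by its allylic oxygen and C9 is hindered.

Step 26
Reactants: 37 19-acetoxy-7α-hydroxy-15-[(tert-butyldiphenylsilyl)oxy]labda-8(17),13Z-dien-2-one
Product: 38 (4S,5R,7R,9R,10S)-19-acetoxy-7α,15-dihydroxylabda-8(17),13Z-dien-2-one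
Conditions: Bu4NF, AcOH, THF, 0 °C to rt
Reagents that add atoms: none
Why: Fluoride cleaves the TBDPS ether, and buffering with acetic acid protects the acetate from migration or cleavage.

## Compound list

1 | prop-2-yn-1-ol | C#CCO | starting material
2 | cyclic alkenylmagnesium alkoxide (4-methyl-2,5-dihydro-1,2-oxamagnesole) | CC1=C[Mg]OC1 | intermediate
3 | (Z)-3-iodo-2-methylprop-2-en-1-ol | OC/C(C)=C\I | intermediate
4 | tert-butyl{[(Z)-3-iodo-2-methylprop-2-en-1-yl]oxy}dimethylsilane | CC(C)(C)[Si](C)(C)OC/C(C)=C\I | intermediate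
5 | but-2-yn-1-ol | CC#CCO | starting material
6 | sodium cyclic alkenylaluminate (Al on the methyl-bearing carbon and on oxygen, two 2-methoxyethoxy groups) | [Na+].CC1=CCO[Al-]1(OCCOC)OCCOC | intermediate
7 | (Z)-3-iodobut-2-en-1-ol | C/C(I)=C/CO | intermediate
8 | tert-butyl{[(Z)-3-iodobut-2-en-1-yl]oxy}diphenylsilane | C/C(I)=C/CO[Si](c1ccccc1)(c1ccccc1)C(C)(C)C | intermediate
9 | (but-3-yn-1-yloxy)(tert-butyl)dimethylsilane | C#CCCO[Si](C)(C)C(C)(C)C | starting material
10 | {(E)-4-[(tert-butyldimethylsilyl)oxy]-2-methylbut-1-en-1-yl}dimethylaluminium | C[Al](C)/C=C(C)/CCO[Si](C)(C)C(C)(C)C | intermediate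
11 | lithium butyl{(E)-4-[(tert-butyldimethylsilyl)oxy]-2-methylbut-1-en-1-yl}dimethylaluminate | [Li+].CCCC[Al-](C)(C)/C=C(C)/CCO[Si](C)(C)C(C)(C)C | intermediate
12 | (E)-5-[(tert-butyldimethylsilyl)oxy]-3-methylpent-2-en-1-ol | OC/C=C(C)/CCO[Si](C)(C)C(C)(C)C | intermediate
13 | {[(E)-5-bromo-3-methylpent-3-en-1-yl]oxy}(tert-butyl)dimethylsilane | BrC/C=C(C)/CCO[Si](C)(C)C(C)(C)C | intermediate
14 | ethyl 3-oxobutanoate | CCOC(=O)CC(C)=O | starting material
15 | ethyl acetoacetate dianion (lithium sodium salt) | [Li+].[Na+].C=C([O-])C=C([O-])OCC | intermediate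
16 | ethyl (E)-9-[(tert-butyldimethylsilyl)oxy]-7-methyl-3-oxonon-6-enoate | CCOC(=O)CC(=O)CC/C=C(C)/CCO[Si](C)(C)C(C)(C)C | intermediate
17 | sodium (Z)-enolate of 16 | [Na+].CCOC(=O)/C=C([O-])/CC/C=C(C)/CCO[Si](C)(C)C(C)(C)C | intermediate
18 | ethyl (2Z,6E)-9-[(tert-butyldimethylsilyl)oxy]-7-methyl-3-{[(trifluoromethyl)sulfonyl]oxy}nona-2,6-dienoate | CCOC(=O)/C=C(OS(=O)(=O)C(F)(F)F)/CC/C=C(C)/CCO[Si](C)(C)C(C)(C)C | intermediate
19 | ethyl (2Z,6E)-9-[(tert-butyldimethylsilyl)oxy]-7-methyl-3-[(trimethylsilyl)methyl]nona-2,6-dienoate | CCOC(=O)/C=C(C[Si](C)(C)C)/CC/C=C(C)/CCO[Si](C)(C)C(C)(C)C | intermediate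
20 | (2Z,6E)-9-[(tert-butyldimethylsilyl)oxy]-7-methyl-3-[(trimethylsilyl)methyl]nona-2,6-dien-1-ol | OC/C=C(C[Si](C)(C)C)/CC/C=C(C)/CCO[Si](C)(C)C(C)(C)C | intermediate
21 | (2Z,6E)-9-[(tert-butyldimethylsilyl)oxy]-7-methyl-3-[(trimethylsilyl)methyl]nona-2,6-dienal | O=C/C=C(C[Si](C)(C)C)/CC/C=C(C)/CCO[Si](C)(C)C(C)(C)C | intermediate
22 | tert-butyldimethyl{[(3E,7Z)-3-methyl-7-[(trimethylsilyl)methyl]deca-3,7,9-trien-1-yl]oxy}silane | C=C/C=C(C[Si](C)(C)C)/CC/C=C(C)/CCO[Si](C)(C)C(C)(C)C | intermediate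
23 | B-alkyl-9-borabicyclo[3.3.1]nonane from 22 (boron on the former terminal vinyl carbon) | C(C/C=C(C[Si](C)(C)C)/CC/C=C(C)/CCO[Si](C)(C)C(C)(C)C)B1C2CCCC1CCC2 | intermediate
24 | (2Z,6Z,10E)-13-[(tert-butyldimethylsilyl)oxy]-1-[(tert-butyldiphenylsilyl)oxy]-3,11-dimethyl-7-[(trimethylsilyl)methyl]trideca-2,6,10-triene | CC(C)(C)[Si](C)(C)OCC/C(C)=C/CC/C(C[Si](C)(C)C)=C/CC/C(C)=C\CO[Si](c1ccccc1)(c1ccccc1)C(C)(C)C | intermediate
25 | (3E,7Z,11Z)-13-[(tert-butyldiphenylsilyl)oxy]-3,11-dimethyl-7-[(trimethylsilyl)methyl]trideca-3,7,11-trien-1-ol | OCC/C(C)=C/CC/C(C[Si](C)(C)C)=C/CC/C(C)=C\CO[Si](c1ccccc1)(c1ccccc1)C(C)(C)C | intermediate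
26 | (3E,7Z,11Z)-13-[(tert-butyldiphenylsilyl)oxy]-3,11-dimethyl-7-[(trimethylsilyl)methyl]trideca-3,7,11-trienal | O=CC/C(C)=C/CC/C(C[Si](C)(C)C)=C/CC/C(C)=C\CO[Si](c1ccccc1)(c1ccccc1)C(C)(C)C | intermediate
27 | {(Z)-3-[(tert-butyldimethylsilyl)oxy]-2-methylprop-1-en-1-yl}chromium dichloride | Cl[Cr](Cl)/C=C(C)\CO[Si](C)(C)C(C)(C)C | intermediate
28 | rac-(2Z,6E,10Z,14Z)-1-[(tert-butyldimethylsilyl)oxy]-16-[(tert-butyldiphenylsilyl)oxy]-2,6,14-trimethyl-10-[(trimethylsilyl)methyl]hexadeca-2,6,10,14-tetraen-4-ol | OC(C/C(C)=C/CC/C(C[Si](C)(C)C)=C/CC/C(C)=C\CO[Si](c1ccccc1)(c1ccccc1)C(C)(C)C)/C=C(C)\CO[Si](C)(C)C(C)(C)C | intermediate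
29 | (2Z,6E,10Z,14Z)-1-[(tert-butyldimethylsilyl)oxy]-16-[(tert-butyldiphenylsilyl)oxy]-2,6,14-trimethyl-10-[(trimethylsilyl)methyl]hexadeca-2,6,10,14-tetraen-4-one | O=C(C/C(C)=C/CC/C(C[Si](C)(C)C)=C/CC/C(C)=C\CO[Si](c1ccccc1)(c1ccccc1)C(C)(C)C)/C=C(C)\CO[Si](C)(C)C(C)(C)C | intermediate
30 | (4R,2Z,6E,10Z,14Z)-1-[(tert-butyldimethylsilyl)oxy]-16-[(tert-butyldiphenylsilyl)oxy]-2,6,14-trimethyl-10-[(trimethylsilyl)methyl]hexadeca-2,6,10,14-tetraen-4-ol | O[C@H](C/C(C)=C/CC/C(C[Si](C)(C)C)=C/CC/C(C)=C\CO[Si](c1ccccc1)(c1ccccc1)C(C)(C)C)/C=C(C)\CO[Si](C)(C)C(C)(C)C | intermediate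
31 | (2R,3S,4R,6E,10Z,14Z)-2,3-epoxy-1-[(tert-butyldimethylsilyl)oxy]-16-[(tert-butyldiphenylsilyl)oxy]-2,6,14-trimethyl-10-[(trimethylsilyl)methyl]hexadeca-6,10,14-trien-4-ol | O[C@H](C/C(C)=C/CC/C(C[Si](C)(C)C)=C/CC/C(C)=C\CO[Si](c1ccccc1)(c1ccccc1)C(C)(C)C)[C@@H]2O[C@]2(C)CO[Si](C)(C)C(C)(C)C | intermediate
32 | (2R,3R,6E,10Z,14Z)-2,3-epoxy-1-[(tert-butyldimethylsilyl)oxy]-16-[(tert-butyldiphenylsilyl)oxy]-2,6,14-trimethyl-10-[(trimethylsilyl)methyl]hexadeca-6,10,14-trien-4-one | O=C(C/C(C)=C/CC/C(C[Si](C)(C)C)=C/CC/C(C)=C\CO[Si](c1ccccc1)(c1ccccc1)C(C)(C)C)[C@@H]2O[C@]2(C)CO[Si](C)(C)C(C)(C)C | intermediate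
33 | 3β-hydroxy-19-[(tert-butyldimethylsilyl)oxy]-15-[(tert-butyldiphenylsilyl)oxy]labda-8(17),13Z-dien-2-one | C=C1CC[C@H]2[C@@](C)(CO[Si](C)(C)C(C)(C)C)[C@@H](O)C(=O)C[C@]2(C)[C@H]1CC/C(C)=C\CO[Si](c3ccccc3)(c3ccccc3)C(C)(C)C | intermediate
34 | 3β,19-dihydroxy-15-[(tert-butyldiphenylsilyl)oxy]labda-8(17),13Z-dien-2-one | C=C1CC[C@H]2[C@@](C)(CO)[C@@H](O)C(=O)C[C@]2(C)[C@H]1CC/C(C)=C\CO[Si](c3ccccc3)(c3ccccc3)C(C)(C)C | intermediate
35 | 3β,19-diacetoxy-15-[(tert-butyldiphenylsilyl)oxy]labda-8(17),13Z-dien-2-one | C=C1CC[C@H]2[C@@](C)(COC(C)=O)[C@@H](OC(C)=O)C(=O)C[C@]2(C)[C@H]1CC/C(C)=C\CO[Si](c3ccccc3)(c3ccccc3)C(C)(C)C | intermediate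
36 | 19-acetoxy-15-[(tert-butyldiphenylsilyl)oxy]labda-8(17),13Z-dien-2-one | C=C1CC[C@H]2[C@@](C)(COC(C)=O)CC(=O)C[C@]2(C)[C@H]1CC/C(C)=C\CO[Si](c3ccccc3)(c3ccccc3)C(C)(C)C | intermediate
37 | 19-acetoxy-7α-hydroxy-15-[(tert-butyldiphenylsilyl)oxy]labda-8(17),13Z-dien-2-one | C=C1[C@H](O)C[C@H]2[C@@](C)(COC(C)=O)CC(=O)C[C@]2(C)[C@H]1CC/C(C)=C\CO[Si](c3ccccc3)(c3ccccc3)C(C)(C)C | intermediate
38 | (4S,5R,7R,9R,10S)-19-acetoxy-7α,15-dihydroxylabda-8(17),13Z-dien-2-one | C=C1[C@H](O)C[C@H]2[C@@](C)(COC(C)=O)CC(=O)C[C@]2(C)[C@H]1CC/C(C)=C\CO | target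

## Count and risks

Total step count: 26. Longest linear sequence: 22 steps (steps 5 to 26, from 9 to 38).

The three steps most likely to fail are step 21, step 25 and step 19.

First risk, step 21 (key step): the Lewis acid may trigger a 1,2-acyl or hydride shift of the epoxy ketone, or the β,γ-olefin may move into conjugation with the ketone, before ring A closes. The fallback for step 21 runs the same bicyclisation at the carbinol oxidation level, which is the established silyl-ether form of the epoxide-initiated, allylsilane-terminated cyclisation. It sets out from compound 31 and comes back to the route at compound 35. Et3SiCl and imidazole in CH2Cl2 should give the triethylsilyl ether F1. MeAlCl2 in CH2Cl2 at −78 °C should then close both rings to the 3β-hydroxy-2α-triethylsilyloxy labdadiene F2, the threo relationship placing the C2 substituent equatorial in the same chair. Ac2O with 4-(dimethylamino)pyridine should give the 3β-acetate F3, pyridinium p-toluenesulfonate in MeOH the 2α-alcohol F4, Dess–Martin oxidation the 3β-acetoxy 2-ketone F5, and HF·pyridine the 19-alcohol F6. Acetylation of the 19-alcohol F6 then gives compound 35.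

Second risk, step 25: the oxidation may be unselective, through attack at the allylic positions of the side-chain olefin, α-oxidation of the ketone, or incomplete facial selectivity at C7. The fallback for step 25 deactivates the side chain electronically instead of relying on intrinsic selectivity. It sets out from compound 36 and comes back to the route at compound 38. Bu4NF buffered with AcOH should give the 15-alcohol F7, and chloroacetyl chloride with pyridine the 15-chloroacetate F8. SeO2 with t-BuOOH should then give the 7α-hydroxy chloroacetate F9. Thiourea with NaHCO3 in EtOH should remove only the chloroacetate and give compound 38.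

Third risk, step 19: threo selectivity of the substrate-directed epoxidation may be insufficient, or the homoallylic C5=C10 olefin may be epoxidised as well; either lowers the enantiopurity of 32. The fallback for step 19 replaces substrate control by reagent control from the primary C19 hydroxyl. It sets out from compound 30 and comes back to the route at compound 31. Ac2O and pyridine should give the carbinol acetate F10, and pyridinium p-toluenesulfonate in MeOH should free the primary Z-allylic alcohol F11. Sharpless asymmetric epoxidation (Ti(OiPr)4 and D-(−)-diethyl tartrate in stoichiometric amount, t-BuOOH, 4 Å molecular sieves, CH2Cl2, −20 °C) should give the epoxy alcohol acetate F12, with the oxirane configured as in 31. TBSCl and imidazole should give the silyl ether F13, and K2CO3 in MeOH should remove the acetate to give compound 31.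

## Further compounds

F1 | step 21 | triethylsilyl ether of 31, (2R,3S,4R,6E,10Z,14Z)-2,3-epoxy-4-[(triethylsilyl)oxy] analogue | CC[Si](CC)(CC)O[C@H](C/C(C)=C/CC/C(C[Si](C)(C)C)=C/CC/C(C)=C\CO[Si](c1ccccc1)(c1ccccc1)C(C)(C)C)[C@@H]2O[C@]2(C)CO[Si](C)(C)C(C)(C)C
F2 | step 21 | 3β-hydroxy-2α-[(triethylsilyl)oxy]-19-[(tert-butyldimethylsilyl)oxy]-15-[(tert-butyldiphenylsilyl)oxy]labda-8(17),13Z-diene | C=C1CC[C@H]2[C@@](C)(CO[Si](C)(C)C(C)(C)C)[C@@H](O)[C@H](O[Si](CC)(CC)CC)C[C@]2(C)[C@H]1CC/C(C)=C\CO[Si](c3ccccc3)(c3ccccc3)C(C)(C)C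
F3 | step 21 | 3β-acetoxy-2α-[(triethylsilyl)oxy]-19-[(tert-butyldimethylsilyl)oxy]-15-[(tert-butyldiphenylsilyl)oxy]labda-8(17),13Z-diene | C=C1CC[C@H]2[C@@](C)(CO[Si](C)(C)C(C)(C)C)[C@@H](OC(C)=O)[C@H](O[Si](CC)(CC)CC)C[C@]2(C)[C@H]1CC/C(C)=C\CO[Si](c3ccccc3)(c3ccccc3)C(C)(C)C
F4 | step 21 | 3β-acetoxy-2α-hydroxy-19-[(tert-butyldimethylsilyl)oxy]-15-[(tert-butyldiphenylsilyl)oxy]labda-8(17),13Z-diene | C=C1CC[C@H]2[C@@](C)(CO[Si](C)(C)C(C)(C)C)[C@@H](OC(C)=O)[C@H](O)C[C@]2(C)[C@H]1CC/C(C)=C\CO[Si](c3ccccc3)(c3ccccc3)C(C)(C)C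
F5 | step 21 | 3β-acetoxy-19-[(tert-butyldimethylsilyl)oxy]-15-[(tert-butyldiphenylsilyl)oxy]labda-8(17),13Z-dien-2-one | C=C1CC[C@H]2[C@@](C)(CO[Si](C)(C)C(C)(C)C)[C@@H](OC(C)=O)C(=O)C[C@]2(C)[C@H]1CC/C(C)=C\CO[Si](c3ccccc3)(c3ccccc3)C(C)(C)C
F6 | step 21 | 3β-acetoxy-19-hydroxy-15-[(tert-butyldiphenylsilyl)oxy]labda-8(17),13Z-dien-2-one | C=C1CC[C@H]2[C@@](C)(CO)[C@@H](OC(C)=O)C(=O)C[C@]2(C)[C@H]1CC/C(C)=C\CO[Si](c3ccccc3)(c3ccccc3)C(C)(C)C
F7 | step 25 | 19-acetoxy-15-hydroxylabda-8(17),13Z-dien-2-one | C=C1CC[C@H]2[C@@](C)(COC(C)=O)CC(=O)C[C@]2(C)[C@H]1CC/C(C)=C\CO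
F8 | step 25 | 19-acetoxy-15-(chloroacetoxy)labda-8(17),13Z-dien-2-one | C=C1CC[C@H]2[C@@](C)(COC(C)=O)CC(=O)C[C@]2(C)[C@H]1CC/C(C)=C\COC(=O)CCl
F9 | step 25 | 19-acetoxy-15-(chloroacetoxy)-7α-hydroxylabda-8(17),13Z-dien-2-one | C=C1[C@H](O)C[C@H]2[C@@](C)(COC(C)=O)CC(=O)C[C@]2(C)[C@H]1CC/C(C)=C\COC(=O)CCl
F10 | step 19 | (4R)-acetate of 30 | CC(=O)O[C@H](C/C(C)=C/CC/C(C[Si](C)(C)C)=C/CC/C(C)=C\CO[Si](c1ccccc1)(c1ccccc1)C(C)(C)C)/C=C(C)\CO[Si](C)(C)C(C)(C)C
F11 | step 19 | (4R,2Z,6E,10Z,14Z)-4-acetoxy-16-[(tert-butyldiphenylsilyl)oxy]-2,6,14-trimethyl-10-[(trimethylsilyl)methyl]hexadeca-2,6,10,14-tetraen-1-ol | CC(=O)O[C@H](C/C(C)=C/CC/C(C[Si](C)(C)C)=C/CC/C(C)=C\CO[Si](c1ccccc1)(c1ccccc1)C(C)(C)C)/C=C(C)\CO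
F12 | step 19 | (2R,3S,4R)-4-acetoxy-2,3-epoxy-16-[(tert-butyldiphenylsilyl)oxy]-2,6,14-trimethyl-10-[(trimethylsilyl)methyl]hexadeca-6,10,14-trien-1-ol (oxirane configured as in 31) | CC(=O)O[C@H](C/C(C)=C/CC/C(C[Si](C)(C)C)=C/CC/C(C)=C\CO[Si](c1ccccc1)(c1ccccc1)C(C)(C)C)[C@@H]2O[C@]2(C)CO
F13 | step 19 | carbinol acetate of 31 (TBS ether of F12) | CC(=O)O[C@H](C/C(C)=C/CC/C(C[Si](C)(C)C)=C/CC/C(C)=C\CO[Si](c1ccccc1)(c1ccccc1)C(C)(C)C)[C@@H]2O[C@]2(C)CO[Si](C)(C)C(C)(C)C
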